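**Plan**
- Enabling feature: in the oxolane, O1 lies between the two benzylic carbons C2 and C5, which are 1,4-related across the methyl-bearing C3–C4 bond. This is the pattern of the termini of a 2,3-dimethylbuta-1,3-diene, so O1 can come from O2.
- Retrosynthesis: the four ring C–H bonds go back to a furan; the furan goes back to a 3,6-dihydro-1,2-dioxine, where both ring C–O bonds are cut to give an (E,E)-diene and O2. The central C3–C4 bond is then cut (alkenylboronate dimerisation), followed by the aryl–alkyne bond, the C1'–aryl bond and the aryl ether O–C2' bond.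
- Forward: one arm is built linearly (ether, ketone, carbinol, propyne, boronate) and dimerised to the twofold-symmetric diene. The only ring then arises as the six-membered dioxine, is contracted to the furan and saturated to the oxolane.
- Stereochemistry: C2' (S) comes from ethyl (R)-lactate by Mitsunobu inversion. C1' (R) comes from chelation-controlled Zn(BH4)2 reduction. The (E,E) geometry comes from syn-borylcupration. The four ring centres come from all-syn hydrogenation of the furan, whose two faces are equivalent.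

Key step: step 8

Remark: the aryl ether is closed with inversion at C2', so the chiral-pool ester is ethyl (R)-lactate. Locants used: oxolane O1, C2–C5; side chain C1' (carbinol carbon) and C2' (ether carbon).

**Route**

Step 1
Reactants: 1 ethyl (R)-lactate; 2 4-bromo-2-methoxyphenol
Product: 3 ethyl (2S)-2-(4-bromo-2-methoxyphenoxy)propanoate
Conditions: PPh3, DIAD, THF, 0 °C → rt
Reagents that add atoms: none
Why: Mitsunobu etherification, in which the phenoxide displaces the oxyphosphonium of the α-hydroxy ester by SN2, so C2' is inverted cleanly from R to S.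

Step 2
Reactants: 3 ethyl (2S)-2-(4-bromo-2-methoxyphenoxy)propanoate
Product: 4 (2S)-2-(4-bromo-2-methoxyphenoxy)-N-methoxy-N-methylpropanamide
Conditions: MeNH(OMe)·HCl, i-PrMgCl, THF, −20 → 0 °C
Reagents that add atoms: N,O-dimethylhydroxylamine hydrochloride, Cl.CNOC
Why: Weinreb amide formation by aminolysis of the ester with the magnesium amide generated in the flask; at this temperature the α-aryloxy centre should not be deprotonated and the aryl bromide should not undergo exchange.

Step 3
Reactants: 4 (2S)-2-(4-bromo-2-methoxyphenoxy)-N-methoxy-N-methylpropanamide; 5 4-bromo-1,2-dimethoxybenzene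
Product: 7 (2S)-2-(4-bromo-2-methoxyphenoxy)-1-(3,4-dimethoxyphenyl)propan-1-one, via (3,4-dimethoxyphenyl)magnesium bromide 6 (not isolated)
Conditions: 5, Mg, THF, reflux; then 4, THF, 0 °C; cold 1 M HCl work-up
Reagents that add atoms: none
Why: Grignard addition to a Weinreb amide stops at the chelated tetrahedral adduct, so the ketone is released only on acidic work-up, without over-addition and without touching C2' or the aryl bromide.

Step 4
Reactants: 7 (2S)-2-(4-bromo-2-methoxyphenoxy)-1-(3,4-dimethoxyphenyl)propan-1-one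
Product: 8 (1R,2S)-2-(4-bromo-2-methoxyphenoxy)-1-(3,4-dimethoxyphenyl)propan-1-ol
Conditions: Zn(BH4)2, Et2O, −20 → 0 °C; aq. NH4Cl
Reagents that add atoms: none
Why: Chelation-controlled (Cram-chelate) ketone reduction: zinc bridges the carbonyl and α-aryloxy oxygens and hydride enters from the chelate face bearing H rather than CH3 at C2', which should give the (1R,2S) erythro carbinol; any threo epimer is removed at this stage.

Step 5
Reactants: 8 (1R,2S)-2-(4-bromo-2-methoxyphenoxy)-1-(3,4-dimethoxyphenyl)propan-1-ol; 9 propyne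
Product: 10 (1R,2S)-1-(3,4-dimethoxyphenyl)-2-[2-methoxy-4-(prop-1-yn-1-yl)phenoxy]propan-1-ol
Conditions: propyne (THF solution, excess), PdCl2(PhCN)2 (cat.), [HP(t-Bu)3]BF4 (cat.), CuI (cat.), i-Pr2NH, dioxane, rt, sealed vessel
Reagents that add atoms: none
Why: Sonogashira coupling; the bulky electron-rich phosphine allows oxidative addition of the electron-rich aryl bromide at room temperature and the free carbinol is tolerated.

Step 6
Reactants: 10 (1R,2S)-1-(3,4-dimethoxyphenyl)-2-[2-methoxy-4-(prop-1-yn-1-yl)phenoxy]propan-1-ol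
Product: 11 (1R,2S)-1-(3,4-dimethoxyphenyl)-2-{2-methoxy-4-[(Z)-2-(4,4,5,5-tetramethyl-1,3,2-dioxaborolan-2-yl)prop-1-en-1-yl]phenoxy}propan-1-ol
Conditions: B2pin2, CuCl (cat.), P(p-tol)3 (cat.), NaOt-Bu (cat.), MeOH (2 equiv), THF, rt
Reagents that add atoms: bis(pinacolato)diboron, CC1(C)OB(OC1(C)C)B1OC(C)(C)C(C)(C)O1
Why: Copper-catalysed formal hydroboration of an aryl alkyl alkyne (syn-borylcupration, then protonation of the alkenylcopper by MeOH): copper goes to the aryl-bearing carbon and boron to the methyl-bearing carbon, and syn addition fixes the aryl group trans to boron.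

Step 7
Reactants: 11 (two molecules) (1R,2S)-1-(3,4-dimethoxyphenyl)-2-{2-methoxy-4-[(Z)-2-(4,4,5,5-tetramethyl-1,3,2-dioxaborolan-2-yl)prop-1-en-1-yl]phenoxy}propan-1-ol
Product: 12 (1E,3E)-1,4-bis{4-[(1R,2S)-1-(3,4-dimethoxyphenyl)-1-hydroxypropan-2-yloxy]-3-methoxyphenyl}-2,3-dimethylbuta-1,3-diene
Conditions: Pd(OAc)2 (cat.), K2CO3, MeOH–H2O, O2 (1 atm), rt → 40 °C
Reagents that add atoms: none
Why: Palladium-catalysed oxidative homocoupling of an alkenylboronate: two transmetalations onto divalent palladium and reductive elimination join the boron-bearing carbons with retention of both alkene geometries, while oxygen returns zerovalent palladium to the divalent state.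

Step 8
Reactants: 12 (1E,3E)-1,4-bis{4-[(1R,2S)-1-(3,4-dimethoxyphenyl)-1-hydroxypropan-2-yloxy]-3-methoxyphenyl}-2,3-dimethylbuta-1,3-diene
Product: 13 cis-3,6-bis{4-[(1R,2S)-1-(3,4-dimethoxyphenyl)-1-hydroxypropan-2-yloxy]-3-methoxyphenyl}-4,5-dimethyl-3,6-dihydro-1,2-dioxine
Conditions: O2 (bubbled), tetraphenylporphyrin (1 mol %), CH2Cl2, white LED, −20 °C
Reagents that add atoms: dioxygen, O=O
Why: Photosensitised singlet oxygen adds across C1 and C4 of the s-cis diene in a concerted suprafacial [4+2] cycloaddition, the hetero-Diels–Alder reaction known for 1,4-diaryl-1,3-dienes. The six-membered 3,6-dihydro-1,2-dioxine closes by this intermolecular cycloaddition, with both benzylic C–O bonds formed in the same event and the O–O bond delivered intact, so one oxygen of O2 already sits between the future C2 and C5. The two new stereocentres (C3 and C6 of the dioxine) are fixed cis by suprafacial addition to the (E,E) geometry; the twofold axis of the diene makes its faces equivalent, so a single diastereomer should form, and both centres are erased in step 9. The step needs periselectivity for [4+2] over the ene reaction at the allylic methyl groups and over [2+2] addition to the electron-rich styrene units. The vicinal 2,3-dimethyl groups make the cisoid conformer accessible with hydrogens at both inside positions, aryl conjugation raises the diene HOMO, and low temperature in an aprotic solvent disfavours the ene channel. The dialkoxyarenes and the free carbinols should be inert to singlet oxygen on this time scale.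

Step 9
Reactants: 13 cis-3,6-bis{4-[(1R,2S)-1-(3,4-dimethoxyphenyl)-1-hydroxypropan-2-yloxy]-3-methoxyphenyl}-4,5-dimethyl-3,6-dihydro-1,2-dioxine
Product: 16 2,5-bis{4-[(1R,2S)-1-(3,4-dimethoxyphenyl)-1-hydroxypropan-2-yloxy]-3-methoxyphenyl}-3,4-dimethylfuran, via cis-γ-hydroxy enone 14 (not isolated), via cyclic hemiketal 15 (not isolated)
Conditions: Et3N, CH2Cl2, 0 °C → rt; then PPTS (cat.), 4 Å MS, rt
Reagents that add atoms: none
Why: Kornblum–DeLaMare rearrangement: the amine removes a benzylic hydrogen next to the peroxide with O–O cleavage to the cis-γ-hydroxy enone, which closes to the hemiketal and loses water under mild acid to aromatise; either benzylic hydrogen leads to the same furan and PPTS is too weak to ionise the side-chain carbinols.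

Step 10
Reactants: 16 2,5-bis{4-[(1R,2S)-1-(3,4-dimethoxyphenyl)-1-hydroxypropan-2-yloxy]-3-methoxyphenyl}-3,4-dimethylfuran
Product: 17 all-cis (2R,3S,4R,5S)-2,5-bis{4-[(1R,2S)-1-(3,4-dimethoxyphenyl)-1-hydroxypropan-2-yloxy]-3-methoxyphenyl}-3,4-dimethyloxolane (CNP0116650.5)
Conditions: H2 (4 bar), Rh/Al2O3 (5 wt % Rh), EtOAc, rt
Reagents that add atoms: none
Why: Heterogeneous cis-hydrogenation of a tetrasubstituted furan delivers all four hydrogens to one face and so sets C2–C5 all-cis; the twofold axis of the furan makes both faces equivalent, so one diastereomer should result, and rhodium on alumina is chosen to spare the benzylic C–O bonds.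

**Compound list**
1 | ethyl (R)-lactate | CCOC(=O)[C@@H](C)O | starting material
2 | 4-bromo-2-methoxyphenol | COc1cc(Br)ccc1O | starting material
3 | ethyl (2S)-2-(4-bromo-2-methoxyphenoxy)propanoate | CCOC(=O)[C@H](C)Oc1ccc(Br)cc1OC | intermediate
4 | (2S)-2-(4-bromo-2-methoxyphenoxy)-N-methoxy-N-methylpropanamide | CON(C)C(=O)[C@H](C)Oc1ccc(Br)cc1OC | intermediate
5 | 4-bromo-1,2-dimethoxybenzene | COc1ccc(Br)cc1OC | starting material
6 | (3,4-dimethoxyphenyl)magnesium bromide | COc1ccc([Mg]Br)cc1OC | intermediate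
7 | (2S)-2-(4-bromo-2-methoxyphenoxy)-1-(3,4-dimethoxyphenyl)propan-1-one | COc1ccc(C(=O)[C@H](C)Oc2ccc(Br)cc2OC)cc1OC | intermediate
8 | (1R,2S)-2-(4-bromo-2-methoxyphenoxy)-1-(3,4-dimethoxyphenyl)propan-1-ol | COc1ccc([C@@H](O)[C@H](C)Oc2ccc(Br)cc2OC)cc1OC | intermediate
9 | propyne | CC#C | starting material
10 | (1R,2S)-1-(3,4-dimethoxyphenyl)-2-[2-methoxy-4-(prop-1-yn-1-yl)phenoxy]propan-1-ol | COc1ccc([C@@H](O)[C@H](C)Oc2ccc(C#CC)cc2OC)cc1OC | intermediate
11 | (1R,2S)-1-(3,4-dimethoxyphenyl)-2-{2-methoxy-4-[(Z)-2-(4,4,5,5-tetramethyl-1,3,2-dioxaborolan-2-yl)prop-1-en-1-yl]phenoxy}propan-1-ol | COc1ccc([C@@H](O)[C@H](C)Oc2ccc(/C=C(C)/B3OC(C)(C)C(C)(C)O3)cc2OC)cc1OC | intermediate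
12 | (1E,3E)-1,4-bis{4-[(1R,2S)-1-(3,4-dimethoxyphenyl)-1-hydroxypropan-2-yloxy]-3-methoxyphenyl}-2,3-dimethylbuta-1,3-diene | COc1ccc([C@@H](O)[C@H](C)Oc2ccc(/C=C(C)/C(C)=C/c3ccc(O[C@@H](C)[C@H](O)c4ccc(OC)c(OC)c4)c(OC)c3)cc2OC)cc1OC | intermediate
13 | cis-3,6-bis{4-[(1R,2S)-1-(3,4-dimethoxyphenyl)-1-hydroxypropan-2-yloxy]-3-methoxyphenyl}-4,5-dimethyl-3,6-dihydro-1,2-dioxine | COc1ccc([C@@H](O)[C@H](C)Oc2ccc([C@@H]3OO[C@H](c4ccc(O[C@@H](C)[C@H](O)c5ccc(OC)c(OC)c5)c(OC)c4)C(C)=C3C)cc2OC)cc1OC | intermediate
14 | (Z)-4-hydroxy-1,4-bis{4-[(1R,2S)-1-(3,4-dimethoxyphenyl)-1-hydroxypropan-2-yloxy]-3-methoxyphenyl}-2,3-dimethylbut-2-en-1-one (both C4 epimers; that centre undefined) | COc1ccc([C@@H](O)[C@H](C)Oc2ccc(C(O)/C(C)=C(C)\C(=O)c3ccc(O[C@@H](C)[C@H](O)c4ccc(OC)c(OC)c4)c(OC)c3)cc2OC)cc1OC | intermediate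
15 | 2,5-bis{4-[(1R,2S)-1-(3,4-dimethoxyphenyl)-1-hydroxypropan-2-yloxy]-3-methoxyphenyl}-3,4-dimethyl-2,5-dihydrofuran-2-ol (ring centres C2 and C5 undefined) | COc1ccc([C@@H](O)[C@H](C)Oc2ccc(C3OC(O)(c4ccc(O[C@@H](C)[C@H](O)c5ccc(OC)c(OC)c5)c(OC)c4)C(C)=C3C)cc2OC)cc1OC | intermediate
16 | 2,5-bis{4-[(1R,2S)-1-(3,4-dimethoxyphenyl)-1-hydroxypropan-2-yloxy]-3-methoxyphenyl}-3,4-dimethylfuran | COc1ccc([C@@H](O)[C@H](C)Oc2ccc(-c3oc(-c4ccc(O[C@@H](C)[C@H](O)c5ccc(OC)c(OC)c5)c(OC)c4)c(C)c3C)cc2OC)cc1OC | intermediate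
17 | all-cis (2R,3S,4R,5S)-2,5-bis{4-[(1R,2S)-1-(3,4-dimethoxyphenyl)-1-hydroxypropan-2-yloxy]-3-methoxyphenyl}-3,4-dimethyloxolane | COc1ccc([C@@H](O)[C@H](C)Oc2ccc([C@H]3O[C@@H](c4ccc(O[C@@H](C)[C@H](O)c5ccc(OC)c(OC)c5)c(OC)c4)[C@@H](C)[C@H]3C)cc2OC)cc1OC | target

**Step count**
Total steps: 10. Longest linear sequence: 10 steps (from 1 or 2 to 17).

**Steps most likely to fail, with fallbacks**

Step 7. Transmetalation of the hindered α-methyl alkenylboronate may be slow, so that protodeboronation or palladium-mediated oxidation of the benzylic carbinols overtakes the homocoupling. The fallback replaces the oxidative dimerisation by a redox-neutral cross-coupling. It sets out from 11: one half is treated with NaOH and then I2 (THF–H2O, 0 °C), an ipso-iododeboronation with retention. This should give (1R,2S)-1-(3,4-dimethoxyphenyl)-2-{4-[(E)-2-iodoprop-1-en-1-yl]-2-methoxyphenoxy}propan-1-ol F1. F1 is then joined to the other half of 11 by Suzuki–Miyaura coupling (Pd(dppf)Cl2, K3PO4, dioxane–H2O, 60 °C, degassed), which returns to diene 12 with both geometries retained.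

Step 8. The ene reaction at the allylic methyl groups, or [2+2] addition and cleavage at the styrene units, may compete with the cycloaddition if the diene twists away from the cisoid form. The fallback changes the mechanism rather than the lamp or sensitiser. Diene 12 is oxygenated with ground-state O2 under radical-cation chain catalysis by the aminium salt [(4-BrC6H4)3N]SbCl6 (cat., CH2Cl2, −78 °C, dark). The diene radical cation captures triplet oxygen at C1, closes onto C4 and is reduced by the next diene molecule; no singlet oxygen is present, so the ene channel is closed. It sets out from 12 and comes back at 13; no new compound arises on the way (F0).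

Step 10. Saturation of the tetrasubstituted furan may stall, and raising pressure or catalyst activity may bring hydrogenolysis at the free electron-rich benzylic carbinols. The fallback masks the carbinols before reduction. It sets out from 16: silylation (TBSOTf, 2,6-lutidine, CH2Cl2, −78 → 0 °C) should give 2,5-bis{4-[(1R,2S)-1-(tert-butyldimethylsilyloxy)-1-(3,4-dimethoxyphenyl)propan-2-yloxy]-3-methoxyphenyl}-3,4-dimethylfuran F2. Hydrogenation under forcing conditions (H2 50 bar, Rh/C, EtOAc, 50 °C) should give the all-cis oxolane bis(silyl ether) F3. Fluoride cleavage (TBAF, THF, rt), which is non-acidic and leaves the epimerisable benzylic ring centres alone, then comes back at 17.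

**Further compounds**
F1 | step 7 | (1R,2S)-1-(3,4-dimethoxyphenyl)-2-{4-[(E)-2-iodoprop-1-en-1-yl]-2-methoxyphenoxy}propan-1-ol | COc1ccc([C@@H](O)[C@H](C)Oc2ccc(/C=C(C)/I)cc2OC)cc1OC
F0 | step 8 | none | none
F2 | step 10 | 2,5-bis{4-[(1R,2S)-1-(tert-butyldimethylsilyloxy)-1-(3,4-dimethoxyphenyl)propan-2-yloxy]-3-methoxyphenyl}-3,4-dimethylfuran | COc1ccc([C@@H](O[Si](C)(C)C(C)(C)C)[C@H](C)Oc2ccc(-c3oc(-c4ccc(O[C@@H](C)[C@H](O[Si](C)(C)C(C)(C)C)c5ccc(OC)c(OC)c5)c(OC)c4)c(C)c3C)cc2OC)cc1OC
F3 | step 10 | all-cis (2R,3S,4R,5S)-2,5-bis{4-[(1R,2S)-1-(tert-butyldimethylsilyloxy)-1-(3,4-dimethoxyphenyl)propan-2-yloxy]-3-methoxyphenyl}-3,4-dimethyloxolane | COc1ccc([C@@H](O[Si](C)(C)C(C)(C)C)[C@H](C)Oc2ccc([C@H]3O[C@@H](c4ccc(O[C@@H](C)[C@H](O[Si](C)(C)C(C)(C)C)c5ccc(OC)c(OC)c5)c(OC)c4)[C@@H](C)[C@H]3C)cc2OC)cc1OC
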